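## The problem

Mallotophenone (7) is an achiral, symmetrical diarylmethane in which two identical, fully substituted benzene rings are joined through one CH2 group, so no ring has to be built if the right arene can be bought. Numbering each ring from the methoxy carbon, the substituents are OMe at C1, CH3 at C2, OH at C3, acetyl at C4, OH at C5 and the bridging methylene at C6. There is no stereocenter to set and none that could direct a reaction, so the task is purely regiochemical: only the oxygen para to the acetyl group is methylated, the C-methyl group lies between that methoxy group and one chelated hydroxyl, and the bridge lies between the methoxy group and the other. The functionality is that of an acylphloroglucinol ether and is not robust: the phenoxides oxidize in air, alkylate on oxygen as well as on carbon and can be dearomatized by a second C-alkylation. The methylene bridge between two such rings is broken and scrambled by hot alkali (retro-Michael reaction through an ortho-quinone methide) and by strong Lewis acids, so late steps must be few and mild. The enabling feature is that the OMe/OH/acetyl/OH pattern of each ring is that of the catalogue compound 1, which has two equivalent unsubstituted ring carbons. Once one of them carries the bridge (C6), the other (C2), ortho to the oxygen on C3 and para to the oxygen on C5, is the single position on each ring where a carbon electrophile can be taken up with return to the aromatic state, and because the two rings are identical and insulated by the sp3 bridge, both C2 positions can be addressed in one operation.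

## Retrosynthesis

**First disconnection (7 to 4 and 5).** The two C2–CH3 bonds of 7 are cut together, passing through the mono-methyl compound 6, to give the bis-acetophenone 4 and two molecules of iodomethane (5). Cutting the bridge first would shift the methylation to the monomer 1, whose two equivalent free ring carbons can take up one or two methyl groups, so that the mono-methyl stage would have to be separated from both neighbours; in 4 the bridge acts as a blocking group and each ring offers one site only. Cutting an O–CH3 or an aryl–acetyl bond would reopen the differentiation of the three oxygens and call for Friedel–Crafts chemistry on an acid-labile diarylmethane. The gain is that both methyl groups are removed in one step by symmetry and that 4 is the direct formaldehyde dimer of a purchasable arene. The forward reaction must alkylate on carbon and not on oxygen, put one methyl group on each ring and leave the bridge intact in methoxide.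

**Second disconnection (4 to 1 and 2).** Both C6–CH2 bonds of 4 are cut, giving two molecules of 1 and formaldehyde (2); in the forward sense the benzylic alcohol 3 is passed. A stepwise coupling through a preformed benzylic electrophile is only needed for unsymmetrical dimers, whereas for a symmetrical one formaldehyde supplies the one carbon at the right oxidation level in a single operation. The precursor is now one bought aromatic compound, already carrying the acetyl group, the methyl ether and both hydroxyls in their final places, plus a one-carbon unit. The forward reaction must stop at the dimer: compound 1 has two equivalent nucleophilic carbons and 4 keeps one on each ring, so 1 is used in excess with 2 as the limiting reagent. Regiochemistry is not in question because the two free carbons of 1 are equivalent.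

## Roads not taken

**Alternative 1:** The acetyl and O-methyl groups are removed first, leading to bis(2,4,6-trihydroxy-3-methylphenyl)methane (A1). Both rings of A1 are then opened at C2–C3 and C5–C6, giving nonane-3,7-dione (A2) and two molecules of malonyl dichloride (A3). The central CH2 of A2 becomes the bridge and its terminal methyls become the ring methyls.

- Forward key step: both carbonyls of A2 are masked as enol ethers and each is C-acylated on both alpha carbons by A3, closing and aromatizing the two rings.
- Merit: the positions of the C-methyl group and the bridge are fixed by the constitution of the chain. There is no C- versus O-alkylation question and no oligomer question. In this respect it is better than the chosen plan, which relies on stoichiometry and innate reactivity.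
- Weak points: A3 tends to O-acylate enol derivatives and close pyranones instead of carbocycles, and the reaction would have to succeed twice in one molecule. A1 is an unacylated bis-phloroglucinol, very easily oxidized and acid-labile at the bridge. A2 is not a stock chemical.
- What still follows A1: a twofold Friedel–Crafts acetylation on a cleavable diarylmethane, then a twofold selective methylation of the hindered oxygen between methyl and bridge.
- Comparison: the chosen plan buys the acetyl group and the correct O-methyl pattern ready-made and needs two steps. Against that stands a longer sequence with its most doubtful reaction at the centre.

**Alternative 2:** Each ring is cut at C2–C3 and C6–C1, so that C1 and C2 with their methoxy and methyl groups come from an alkyne. The product of the ring-forming step is bis[6-(benzyloxy)-4-hydroxy-2-methoxy-3-methylphenyl]methane (A4). Its precursors are 2,2'-methylenebis[3-(benzyloxy)cyclobut-2-en-1-one] (A5) and two molecules of 1-methoxyprop-1-yne (A6).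

- Forward key step: a twofold Danheiser benzannulation. Heating A5 opens each cyclobutenone to a vinylketene, which adds A6 in a (2+2) cycloaddition. A 4π ring opening and a 6π electrocyclization then give the phenol.
- Merit: the regiochemistry is dictated by the polarity of the ynol ether, so methoxy, methyl and hydroxyl arrive in the right order and the three oxygens are differentiated from the start. This is better control than the chosen plan can claim.
- Weak points: A5 is a doubly strained, thermally sensitive vinylogous ester that would need several steps of its own. A6 is volatile and not a shelf reagent. After A4, an acetylation at C4 of each ring and removal of both benzyl groups are still required.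
- Comparison: complete positional control is bought with a sequence several times longer. The chosen plan sets against it two steps from catalogue materials and a single selectivity question (carbon versus oxygen) at its end.

**Alternative 3:** All six aryl C–O bonds are cut, leading from bis(2,4,6-trimethoxy-3-methylphenyl)methane (A7) back to bis(2,4,6-tribromo-3-methylphenyl)methane (A8).

- Forward key step: a sixfold Ullmann-type ether synthesis, in which methoxide under mediation by CuI (monovalent copper) replaces every bromide of A8.
- Merit: all intermediates are robust, non-phenolic compounds. The C-methyl groups and the bridge are present from the start, so neither oligomers nor C- versus O-alkylation arise. In handling and in freedom from statistical mixtures this road is superior.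
- Weak points: six substitutions at bromides that are each flanked by ortho substituents invite hydrodebromination at every site. Six halogens are introduced only to be discarded. After A7, the acetyl groups must be installed by Friedel–Crafts acylation on a diarylmethane that acid can cleave.
- The demethylation: four of the six methyl ethers must then be cleaved. Chelation to the new acetyl group would direct BCl3 to the two ethers ortho to it on each ring, which is the pattern needed. The ether that must survive is, however, flanked by methyl and bridge and twisted out of the ring plane, so it is more basic than an ordinary anisole ether and could be lost as well, and the same Lewis acids endanger the electron-rich diarylmethane.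
- Comparison: the chosen plan needs no demethylation and no halogen, and its late step is run in base at or below room temperature, where the bridge is safer.

Key step: step 2

Assumption: compound 1 (2′,6′-dihydroxy-4′-methoxyacetophenone) is taken as a catalogue chemical; ring positions are numbered C1 (OMe) to C6 (bridge) as defined in the first section.

## Route

Step 1
Reactants: 1 1-(2,6-dihydroxy-4-methoxyphenyl)ethanone (5 equiv); 2 formaldehyde (37% aqueous solution, 1 equiv)
Product: 4 bis(3-acetyl-2,4-dihydroxy-6-methoxyphenyl)methane, via benzylic alcohol 3 (not isolated)
Conditions: 37% aq. CH2O (1 equiv), 1 (5 equiv), KOH (cat.), MeOH–H2O, 0 °C to rt, N2; then 1 M HCl; excess 1 recovered by chromatography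
Reagents that add atoms: formaldehyde (2), C=O
Why: Base-catalysed hydroxymethylation of the phenoxide of 1 at one of its two equivalent free ring carbons gives benzylic alcohol 3, which loses water to an ortho-quinone methide that a second phenoxide of 1 captures in a Michael addition (Lederer–Manasse-type condensation, the standard way of forming methylene-bis-acylphloroglucinols). The fivefold excess of 1 over the limiting formaldehyde should keep chain growth through the remaining free carbon of 4 low, and the chelated acetyl groups and the methyl ether are inert to dilute alkali at room temperature.

Step 2
Reactants: 4 bis(3-acetyl-2,4-dihydroxy-6-methoxyphenyl)methane; 5 iodomethane
Product: 7 mallotophenone [bis(3-acetyl-2,4-dihydroxy-6-methoxy-5-methylphenyl)methane], via mono-C-methyl dimer 6 (not isolated)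
Conditions: NaOMe (2.2 equiv), MeI (2.2 equiv), MeOH, 0 °C to rt, Ar; then 1 M HCl
Reagents that add atoms: iodomethane (5), CI
Why: Sodium methoxide converts each ring of 4 into its delocalized phenoxide, whose carbon C2, ortho to the oxygen on C3 and para to the oxygen on C5, attacks iodomethane in an SN2 reaction; the resulting cyclohexadienone tautomerizes to the methylated phenol, and the same event on the second ring takes mono-C-methyl dimer 6 on to 7. The closest known reaction type is the nuclear C-methylation of acylphloroglucinol and polyhydroxyacetophenone anions with iodomethane and alkoxide in methanol. No ring is closed and no stereocenter is created, so there is no mode of closure and no element of stereocontrol to specify. The step needs alkylation on carbon and not on oxygen, at C2 and not at the substituted carbons C4 and C6, and one methyl group per ring. Carbon attack is favoured because methanol hydrogen-bonds to the phenoxide oxygen, the other hydroxyl of each ring is tied to the acetyl carbonyl, and iodomethane is a soft electrophile. C2 is the only unsubstituted ring carbon, so only there can alkylation be followed by return to the aromatic ring, whereas attack at C6 or C4 would build a quaternary centre in a hindered position and leave a non-aromatic dienone. Base and iodomethane are both held near one equivalent per ring, so a ring is returned to the neutral phenol once it has been methylated, which together with the low temperature should restrain a second, dearomatizing alkylation and limit base-induced scission of the bridge. The two rings are insulated by the sp3 bridge carbon and are expected to react independently and alike, which is what allows both aryl–CH3 bonds to be formed in one operation.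

## Compound list

1 | 1-(2,6-dihydroxy-4-methoxyphenyl)ethanone | COc1cc(O)c(C(C)=O)c(O)c1 | starting material
2 | formaldehyde | C=O | starting material
3 | 1-[2,6-dihydroxy-3-(hydroxymethyl)-4-methoxyphenyl]ethanone | COc1cc(O)c(C(C)=O)c(O)c1CO | intermediate
4 | bis(3-acetyl-2,4-dihydroxy-6-methoxyphenyl)methane | COc1cc(O)c(C(C)=O)c(O)c1Cc1c(O)c(C(C)=O)c(O)cc1OC | intermediate
5 | iodomethane | CI | starting material
6 | (3-acetyl-2,4-dihydroxy-6-methoxy-5-methylphenyl)(3-acetyl-2,4-dihydroxy-6-methoxyphenyl)methane | COc1c(C)c(O)c(C(C)=O)c(O)c1Cc1c(O)c(C(C)=O)c(O)cc1OC | intermediate
7 | mallotophenone, bis(3-acetyl-2,4-dihydroxy-6-methoxy-5-methylphenyl)methane | COc1c(C)c(O)c(C(C)=O)c(O)c1Cc1c(O)c(C(C)=O)c(O)c(C)c1OC | target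

## Step count and risk assessment

Total step count: 2. Longest linear sequence: 2 steps (1 to 4 to 7).

The route has only two steps, so the assessment covers both: the key step and the one other step.

**Step 2 (key step).** The most likely failure is loss of site control in the alkylation:

- methylation on a phenoxide oxygen instead of on C2;
- a second, dearomatizing methylation at C2, or ipso attack at the bridge-bearing carbon C6;
- incomplete reaction on one of the two rings, giving mixtures that are hard to separate because every component is a dimer;
- methoxide-induced retro-Michael scission and scrambling of the methylene bridge if the reaction has to be warmed.

Fallback: the order of the two bond-forming events would be reversed. Compound 1 would be C-methylated as the monomer (NaOMe, MeI, MeOH, the nuclear methylation on the substrate class for which it is established) to 1-(2,6-dihydroxy-4-methoxy-3-methylphenyl)ethanone (F1), which would be separated from unchanged 1 and from doubly methylated material. F1 would then be condensed with formaldehyde (2, half an equivalent) in dilute aqueous KOH to give 7 directly. In this order the bridge is never exposed to the methylating medium, no bridge-bearing carbon is present during the alkylation, and F1 has a single free ring carbon, so the bridging can give nothing but the dimer. The fallback sets out from 1 and comes back to the route at 7. Its price is the loss of the two-directional step and a statistical monomethylation of 1.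

**Step 1.** The most likely failure is over-condensation. Each ring of 4 keeps one nucleophilic carbon that is about as reactive as those of 1, so chain growth to trimers and higher oligomers competes with dimer formation whenever formaldehyde meets 4 instead of 1. The equilibrating medium can also redistribute methylene units.

Fallback: one of the two equivalent ring carbons of 1 would be blocked before bridging. Monobromination of 1 (N-bromosuccinimide, 1 equiv, MeCN, 0 °C) should give 1-(3-bromo-2,6-dihydroxy-4-methoxyphenyl)ethanone (F2). The halogen lowers the nucleophilicity of the ring, so a second bromination should be slower than the first. F2 has a single free ring carbon and is expected to condense with formaldehyde (2) in dilute aqueous KOH to bis(3-acetyl-5-bromo-2,4-dihydroxy-6-methoxyphenyl)methane (F3). F3 is the only bridged product that F2 can give, and F3 itself has no free ring carbon left, so the chain cannot grow. Hydrogenolysis of both C–Br bonds of F3 with H2 over Pd/C in methanol containing NaOAc at room temperature should leave the diarylmethane C–C bonds and the chelated ketones untouched and convert F3 into 4. The fallback sets out from 1 and comes back to the route at 4, two operations later than planned.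

## Further compounds

F1 | step 2 | 1-(2,6-dihydroxy-4-methoxy-3-methylphenyl)ethanone | COc1cc(O)c(C(C)=O)c(O)c1C
F2 | step 1 | 1-(3-bromo-2,6-dihydroxy-4-methoxyphenyl)ethanone | COc1cc(O)c(C(C)=O)c(O)c1Br
F3 | step 1 | bis(3-acetyl-5-bromo-2,4-dihydroxy-6-methoxyphenyl)methane | COc1c(Br)c(O)c(C(C)=O)c(O)c1Cc1c(O)c(C(C)=O)c(O)c(Br)c1OC
A1 | alternative 1 | bis(2,4,6-trihydroxy-3-methylphenyl)methane | Cc1c(O)cc(O)c(Cc2c(O)cc(O)c(C)c2O)c1O
A2 | alternative 1 | nonane-3,7-dione | CCC(=O)CCCC(=O)CC
A3 | alternative 1 | malonyl dichloride | O=C(Cl)CC(=O)Cl
A4 | alternative 2 | bis[6-(benzyloxy)-4-hydroxy-2-methoxy-3-methylphenyl]methane | COc1c(C)c(O)cc(OCc2ccccc2)c1Cc1c(OCc2ccccc2)cc(O)c(C)c1OC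
A5 | alternative 2 | 2,2'-methylenebis[3-(benzyloxy)cyclobut-2-en-1-one] | O=C1CC(OCc2ccccc2)=C1CC1=C(OCc2ccccc2)CC1=O
A6 | alternative 2 | 1-methoxyprop-1-yne | CC#COC
A7 | alternative 3 | bis(2,4,6-trimethoxy-3-methylphenyl)methane | Cc1c(OC)cc(OC)c(Cc2c(OC)cc(OC)c(C)c2OC)c1OC
A8 | alternative 3 | bis(2,4,6-tribromo-3-methylphenyl)methane | Cc1c(Br)cc(Br)c(Cc2c(Br)cc(Br)c(C)c2Br)c1Br
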